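## Structural features

The target (25) is an achiral, unsymmetrical dimer: two 1-(2,6-dihydroxyphenyl)nonan-1-one arms (rings C and D, each a 2-acylresorcinol) end at C9 on two catechol rings, A and B, which are joined by a biaryl bond. The halves differ only in where the biaryl bond sits: on ring A (C1 = biaryl carbon) the hydroxyls are at C2 and C3 and the chain at C5, so the biaryl carbon is ortho to a hydroxyl and meta to the chain, whereas on ring B the biaryl carbon C1' is ortho to the chain (C2') and the hydroxyls are at C4' and C5'. There is no stereocentre, and the biaryl axis carries only two ortho substituents (O on ring A, CH2 on ring B), so no stereochemical issue arises in the target. The fragile groups are the eight free phenols, above all the two catechols, which air oxidises to ortho-quinones under base, and the two enolisable aryl ketones; all are masked until the last step. The real difficulty is the unsymmetrical, electron-rich, ortho-substituted biaryl bond between two differently substituted catechols, together with two long chains that should not double the step count. The key step exploits the ring A pattern C1(aryl)–C2(O)–C3(O) with the chain at C5, which is the pattern of a 2-aryl-4-alkylcyclohex-2-en-1-one: the carbonyl carbon is C2 of ring A, the aryl-bearing alkene carbon is C1, the alkyl-bearing sp3 carbon is C5 and the alpha-prime methylene is C3. Ring A can therefore be built by Michael–aldol annulation with ring B already attached and aromatised afterwards.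

## Logic of the disconnections

25 from 24. The eight aryl O–CH3 bonds are cut last in the forward sense; in reverse, all eight phenols are masked as methyl ethers. Free catechols and acylresorcinols tolerate neither the organometallic nor the oxidative steps, and methyl is the group that 1 and 21 already carry. The gain is a robust series of intermediates. The demand is one exhaustive Lewis-acid ether cleavage that leaves both ketones untouched.

24 from 20 and 21 (through 23 and 22). Both C(carbonyl)–C(aryl) bonds to rings C and D are cut. The carbon between the two oxygens of 21 is reached by directed lithiation and not by electrophilic acylation, so the ring must be the nucleophile. Rings C and D become a purchased arene, used twice, and the problem shrinks to 20. The forward steps must add 22 twice, once to each enolisable aldehyde group at low temperature, and then oxidise the hindered, acid-sensitive carbinols of 23 under buffered conditions.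

20 from 17 (through 19 and 18). The two C9–O bonds at the chain ends are removed, leaving two terminal vinyl groups. Vinyl groups are inert to every earlier reagent and are identical at both chain ends, so both arms are elaborated in the same flasks. The demand is anti-Markovnikov hydroboration of two monosubstituted alkenes and an oxidation that stops at the aldehyde.

17 from 13 (through 16, 15 and 14). Ring A is dearomatised: the C–O bond at the alpha-prime carbon and the two O–CH3 bonds are cut and the ring returns to the cyclohexenone level. This works because 16 is a tautomer of 15, and 15 is 13 plus one oxygen at C6 and one oxidation. The gain is decisive: the biaryl bond of 17 becomes the C2–aryl bond of an enone, so no aryl–aryl coupling is needed. The forward steps need kinetic enolisation of 13 at C6 and not C4, and oxidants that spare the terminal alkenes and the new catechol. The stereocentres of 13 and 14 need no control because both vanish in 16.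

13 from 8 and 9 (through 10, 11 and 12). The ring bonds C4–C5 (Michael) and C2=C3 (aldol condensation) are cut, which is the 1,5-dicarbonyl relationship of 11. The chain-bearing carbon goes to a stock aldehyde and ring B, with its chain, goes to a vinyl ketone; both fragments carry the same non-8-enyl chain. Ring A is made from two open-chain pieces in one operation. The demands are that 8, which polymerises easily and is itself a potential Michael donor, is captured by 10 faster than it reacts with itself, and that the aldol closes only through the benzylic carbon.

8 from 6 (through 7). The C(carbonyl)–C(vinyl) bond is cut. Acylation of a vinyl nucleophile by 6 stops at the ketone because 7 does not collapse before the quench. The demand is addition faster than benzylic deprotonation and a quench that prevents re-addition of the liberated hydroxylamine. 8 is made last and used at once.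

6 from 3 and 4 (through 5). The aryl–CH2 bond of the ring B chain is cut. An sp2–sp3 coupling of an aryl bromide with a primary alkylborane is reliable, and 4 is symmetrical, so hydroboration of either end gives the same 5 and leaves the vinyl group needed later. The demand is hydroboration at one end only (excess 4) and a catalyst that activates an electron-rich, ortho-substituted bromide.

3 from 1 (through 2). The amide C–N bond is cut, back to a purchased acid that already has bromine ortho to the side chain and both ring B oxygens in place. The amide precedes the coupling so that no free carboxylic acid enters step 2. The demand is activation mild enough not to enolise the arylacetyl unit.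

## Other disconnections considered

Alternative 1: The cut goes through both benzylic C8=C9 bonds (chains numbered from the ketone carbon). It divides the molecule into the tetrabenzylated biaryl dialdehyde A1 and two equivalents of the ketone-bearing phosphonium salt A2. Forward, the ylide of A2 would olefinate both formyl groups of A1 to the bis(Z-styrene) A3. One hydrogenation over Pd/C would then saturate both alkenes and remove all eight benzyl groups to give 25.
- In its favour: maximal convergence, all four rings bought as arenes, irrelevant alkene geometry, and a neutral final unmasking without a Lewis acid. On these points and on step count this plan is the better of the two.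
- Against it here: A1 is an unsymmetrical biaryl of two electron-rich rings and needs a cross-coupling whose ring B partner is ortho-substituted. The ylide of A2 is non-stabilised and carries an enolisable ketone in the same molecule, so proton transfer and self-condensation would compete with olefination of the hindered ring B aldehyde. Hydrogenolysis of eight benzyl ethers beside two aryl ketones could stall or over-reduce the carbonyls.
- Comparison: the chosen plan is longer and linear, but it makes the biaryl bond by ring construction, where connectivity fixes the regiochemistry, and never exposes a ketone to a carbanion. The two plans are equal in handling both arms by twofold operations.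

Alternative 2: The cut takes rings C and D apart at the bonds C(OH)–C(acyl-bearing) and C(OSi)–CH, giving the bis(siloxyalkyne) A4 and two equivalents of cyclobut-2-en-1-one A5. Forward, heating A4 with A5 would start a cascade of four-electron ring opening, [2+2] cycloaddition to the alkyne, a second ring opening and six-electron electrocyclisation. This would give the bis(resorcinol monosilyl ether) A6; desilylation, ketal hydrolysis and ether cleavage would follow.
- In its favour: the mechanism locks the acyl carbon between the two ring oxygens, and the conditions are neutral and thermal with no organolithium. In regiocontrol it is the equal of the directed lithiation of the chosen plan.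
- Against it here: rings C and D are the part of 25 that can be bought. The unsubstituted A5 is volatile and polymerises readily, and it would have to react twice with an alkyne hindered by a fully substituted propargylic ketal carbon. A4 needs a long synthesis that still contains the whole biaryl problem, and three deprotections follow the key step.
- Comparison: the mechanism is elegant, but the key step is spent on the easy rings. The chosen plan uses ring synthesis where it solves the hard bond. In step economy this alternative is clearly the weaker.

Alternative 3: The cut goes through both C7–C8 bonds, giving the biaryl bis(propanoic acid) A7 (as tetrapivalate) and the 8-aryl-8-oxooctanoic acid A8 (as bis-pivalate). Forward, co-electrolysis at a platinum anode in partly neutralised methanol would decarboxylate both acids to primary radicals. Their cross-coupling would give the octapivalate A9, and ester cleavage would give 25.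
- In its favour: the arms are joined at unfunctionalised sp3 carbons, so nothing remains to adjust at the junction. No organometallic reagent is used. The acyl groups protect the arenes against anodic oxidation and come off without a Lewis acid. In the mildness of the last step and in step count after the fragments it is the better plan.
- Against it here: mixed Kolbe coupling is statistical. A twofold heterocoupling on a diacid needs a large excess of A8 and would still suffer from homocoupling of the excess partner, from singly coupled material and from oligomerisation of A7. The electron-rich biaryl may be oxidised at the anode, and pivalates may be transesterified in methanolic carboxylate. A7 still needs the unsymmetrical biaryl.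
- Comparison: this route is equal to alternative 1 in convergence and weaker than the chosen plan in selectivity and material throughput. The chosen plan secures its chemoselectivity by ring-size constraints and not by statistics.

Key step: step 4

Remarks on the chemistry (assumptions)
- 25 has no stereocentre. 11, 12, 13, 14 and 23 are racemic or mixtures of diastereomers and are drawn without descriptors; all of these centres are lost again.
- 1 is taken to be a catalogue compound.
- Metal enolates, metal alkoxides and boron aryloxides that are only the pre-work-up salts of a numbered compound are not numbered separately.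
- Atom bookkeeping for the key step: C2 of 9 becomes C4 of 13, and C3–C11 of 9 are its non-8-enyl substituent. The vinyl CH2 and CH of 8 become C5 and C6, the benzylic carbon of 8 becomes C2, and C1 of 9 becomes C3. After step 8 each chain has nine carbons (eight methylenes and the future ketone carbon), as 25 requires.
- Stoichiometry of the twofold steps: steps 7 to 12 act on both arms or both catechol oxygens at once and consume two or more molecules of the named reagent per molecule of substrate. In step 10 two molecules of 21 are built into each molecule of 20, one per aldehyde group, and no atom is lost, so 23 is the sum of 20 and two molecules of 21.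
- Design choices made for safety: the amide is made before the coupling; 8 is never stored; 10 is preformed and used in excess with no free amine; a potassium enolate is used in step 5; activated DMSO is used in step 6 so the new catechol does not meet an oxidant that attacks phenols; in step 10 the arene is kept in slight excess over n-BuLi so that no alkyllithium reaches the aldehyde.

## Route

Step 1
Reactants: 1 (2-bromo-4,5-dimethoxyphenyl)acetic acid
Product: 3 2-(2-bromo-4,5-dimethoxyphenyl)-N-methoxy-N-methylacetamide, via acyl imidazole 2 (not isolated)
Conditions: 1,1'-carbonyldiimidazole, CH2Cl2, rt; then MeNHOMe·HCl, rt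
Reagents that add atoms: N,O-dimethylhydroxylamine hydrochloride, CNOC.Cl
Why: Amide formation through an acyl imidazole; the acid is activated without a base strong enough to enolise the arylacetyl unit, and the released imidazole neutralises the hydrochloride. Making the amide first keeps a free carboxylic acid out of the coupling.

Step 2
Reactants: 4 nona-1,8-diene; 3 2-(2-bromo-4,5-dimethoxyphenyl)-N-methoxy-N-methylacetamide
Product: 6 2-[4,5-dimethoxy-2-(non-8-en-1-yl)phenyl]-N-methoxy-N-methylacetamide, via B-(non-8-en-1-yl)-9-BBN 5 (not isolated)
Conditions: 4 (4 equiv), 9-BBN, THF, 0 °C to rt; then 3, Pd(OAc)2, SPhos, K3PO4, THF/H2O, 65 °C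
Reagents that add atoms: none
Why: B-alkyl Suzuki–Miyaura coupling; the excess of the symmetrical diene keeps hydroboration at one terminus, 9-BBN places boron on the terminal carbon, and the bulky electron-rich phosphine lets zerovalent palladium insert into the electron-rich, ortho-substituted aryl bromide. The amide and the remaining vinyl group should be inert to the phosphate base.

Step 3
Reactants: 6 2-[4,5-dimethoxy-2-(non-8-en-1-yl)phenyl]-N-methoxy-N-methylacetamide
Product: 8 1-[4,5-dimethoxy-2-(non-8-en-1-yl)phenyl]but-3-en-2-one, via chelated magnesium hemiaminal 7 (not isolated)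
Conditions: CH2=CHMgBr, THF, −20 to 0 °C; inverse quench into cold 1 M HCl/Et2O; BHT, used at once
Reagents that add atoms: vinylmagnesium bromide, C=C[Mg]Br
Why: Weinreb ketone synthesis; the five-membered magnesium chelate 7 persists until the quench, so the enone never meets the Grignard reagent. Pouring into cold acid protonates the released N,O-dimethylhydroxylamine before it can add to the enone.

Step 4
Reactants: 9 undec-10-enal; 8 1-[4,5-dimethoxy-2-(non-8-en-1-yl)phenyl]but-3-en-2-one
Product: 13 rac-2-[4,5-dimethoxy-2-(non-8-en-1-yl)phenyl]-4-(non-8-en-1-yl)cyclohex-2-en-1-one, via enamine 10 (not isolated), via keto aldehyde 11 (not isolated), via aldol 12 (not isolated)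
Conditions: 9 (1.5 equiv), pyrrolidine (1.5 equiv), 4 Å molecular sieves, toluene, 0 °C; then 8, 0 °C to rt; then AcOH, NaOAc, H2O, 70 °C
Reagents that add atoms: none
Why: Enamine Michael addition followed by intramolecular aldol condensation, the Robinson-type synthesis of 4-substituted cyclohex-2-enones from an aldehyde and a vinyl ketone. The preformed enamine 10 attacks the CH2 terminus of enone 8 through its beta carbon (the former C2 of 9), which forms the C4–C5 bond of the future ring, and buffered hydrolysis releases pyrrolidine and the 1,5-keto aldehyde 11. The benzylic methylene of 11, acidified by both the ketone and ring B, then adds to the aldehyde as its enol or pyrrolidine enamine in a 6-(enolendo)-exo-trig closure to the aldol 12, and E1cB loss of water gives the aryl-conjugated enone 13. Chemoselectivity of the closure follows from ring size: the aldehyde alpha carbon and the other ketone alpha carbon could only form four-membered rings, so the six-membered mode has no intramolecular competitor. The first bond is regiochemically fixed because attack of the enamine nitrogen on the enone is reversible whereas carbon attack is not, and the enone is electrophilic only at its unsubstituted terminus. The one new stereocentre (C4) has no controlling element, so 13 is racemic, which is harmless because C4 becomes an aromatic carbon in step 6. Using 10 in excess with no free amine should suppress self-addition of 8 through its own acidic methylene and a second alkylation of the first adduct.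

Step 5
Reactants: 13 rac-2-[4,5-dimethoxy-2-(non-8-en-1-yl)phenyl]-4-(non-8-en-1-yl)cyclohex-2-en-1-one
Product: 14 2-[4,5-dimethoxy-2-(non-8-en-1-yl)phenyl]-6-hydroxy-4-(non-8-en-1-yl)cyclohex-2-en-1-one (racemic mixture of diastereomers)
Conditions: KN(SiMe3)2, THF, −78 °C; then 2-(benzenesulfonyl)-3-phenyloxaziridine, −78 °C; sat. NH4Cl
Reagents that add atoms: 2-(benzenesulfonyl)-3-phenyloxaziridine, O=S(=O)(c1ccccc1)N1OC1c1ccccc1
Why: Kinetic deprotonation of a cyclohexenone at low temperature takes an alpha-prime hydrogen (C6), and the cross-conjugated enolate is hydroxylated by electrophilic oxygen transfer from the N-sulfonyloxaziridine, which does not touch the terminal alkenes. The potassium enolate is chosen because it does not add to the sulfonimine by-product; the configuration of the new carbinol carbon is irrelevant since C4 and C6 both become aromatic carbons.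

Step 6
Reactants: 14 2-[4,5-dimethoxy-2-(non-8-en-1-yl)phenyl]-6-hydroxy-4-(non-8-en-1-yl)cyclohex-2-en-1-one
Product: 16 4',5'-dimethoxy-2',5-di(non-8-en-1-yl)-[1,1'-biphenyl]-2,3-diol, via ene-dione 15 (not isolated)
Conditions: (COCl)2, DMSO, CH2Cl2, −78 °C; then Et3N, −78 °C to rt, argon
Reagents that add atoms: none
Why: Swern oxidation of the acyloin gives the cyclohex-3-ene-1,2-dione 15, a non-aromatic tautomer of the catechol; amine-mediated enolisation towards C5 and then loss of the doubly vinylogous C4 hydrogen as a proton aromatise ring A. The slight excess of activated DMSO decomposes well below 0 °C, so little oxidant should remain when the catechol forms on warming, and the terminal alkenes are inert.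

Step 7
Reactants: 16 4',5'-dimethoxy-2',5-di(non-8-en-1-yl)-[1,1'-biphenyl]-2,3-diol
Product: 17 2,3,4',5'-tetramethoxy-2',5-di(non-8-en-1-yl)-1,1'-biphenyl
Conditions: MeI, K2CO3, DMF, rt, argon
Reagents that add atoms: iodomethane, CI
Why: Williamson O-methylation of both catechol hydroxyls; exclusion of air protects the catecholate until it is capped. The crude catechol from step 6 is used directly.

Step 8
Reactants: 17 2,3,4',5'-tetramethoxy-2',5-di(non-8-en-1-yl)-1,1'-biphenyl
Product: 19 9,9'-(2,3,4',5'-tetramethoxy-[1,1'-biphenyl]-2',5-diyl)di(nonan-1-ol), via bis(9-BBN) adduct 18 (not isolated)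
Conditions: 9-BBN, THF, 0 °C to rt; then NaOH, H2O2, H2O, 0 °C to rt
Reagents that add atoms: hydrogen peroxide, OO
Why: Twofold hydroboration–oxidation; 9-BBN adds boron to the terminal carbon of each monosubstituted alkene and alkaline peroxide replaces boron by hydroxyl with retention. The tetramethoxybiaryl is inert.

Step 9
Reactants: 19 9,9'-(2,3,4',5'-tetramethoxy-[1,1'-biphenyl]-2',5-diyl)di(nonan-1-ol)
Product: 20 9,9'-(2,3,4',5'-tetramethoxy-[1,1'-biphenyl]-2',5-diyl)dinonanal
Conditions: DMP, pyridine, CH2Cl2, 0 °C to rt
Reagents that add atoms: none
Why: Dess–Martin oxidation of both primary alcohols stops at the aldehyde under buffered, anhydrous conditions.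

Step 10
Reactants: 21 1,3-dimethoxybenzene; 20 9,9'-(2,3,4',5'-tetramethoxy-[1,1'-biphenyl]-2',5-diyl)dinonanal
Product: 23 9,9'-(2,3,4',5'-tetramethoxy-[1,1'-biphenyl]-2',5-diyl)bis[1-(2,6-dimethoxyphenyl)nonan-1-ol] (mixture of diastereomers), via 2,6-dimethoxyphenyllithium 22 (not isolated)
Conditions: 21 (3.0 equiv), n-BuLi (2.8 equiv), THF, 0 °C to rt; then 20 (1.0 equiv), −78 °C; sat. NH4Cl
Reagents that add atoms: 1,3-dimethoxybenzene (second equivalent of 21 which also enters as 22), COc1cccc(OC)c1
Why: Directed ortho-lithiation of 21 occurs at C2, between the two methoxy groups, and two molecules of the aryllithium 22 add, one to each aldehyde group of 20, so that 23 contains 20 and two molecules of 21 with no atom lost. Low temperature, an excess of 22 and the absence of free n-BuLi favour addition over enolisation; the two remote carbinol centres are lost in step 11.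

Step 11
Reactants: 23 9,9'-(2,3,4',5'-tetramethoxy-[1,1'-biphenyl]-2',5-diyl)bis[1-(2,6-dimethoxyphenyl)nonan-1-ol]
Product: 24 9,9'-(2,3,4',5'-tetramethoxy-[1,1'-biphenyl]-2',5-diyl)bis[1-(2,6-dimethoxyphenyl)nonan-1-one]
Conditions: DMP, pyridine, CH2Cl2, rt
Reagents that add atoms: none
Why: Dess–Martin oxidation of the two benzylic carbinols to aryl ketones; the pyridine buffer prevents acid-induced ionisation of the electron-rich carbinols.

Step 12
Reactants: 24 9,9'-(2,3,4',5'-tetramethoxy-[1,1'-biphenyl]-2',5-diyl)bis[1-(2,6-dimethoxyphenyl)nonan-1-one]
Product: 25 9,9'-(2,3,4',5'-tetrahydroxy-[1,1'-biphenyl]-2',5-diyl)bis[1-(2,6-dihydroxyphenyl)nonan-1-one] (CNP0305015.0)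
Conditions: BBr3 (excess), CH2Cl2, −78 °C to rt; then MeOH, H2O, 0 °C, argon
Reagents that add atoms: none
Why: Lewis-acid cleavage of aryl methyl ethers: boron coordinates each ether oxygen and bromide removes the methyl group. The ethers flanking the ketones are assisted by chelation, the catechol ethers are standard substrates, and the aryl ketones are inert to the reagent.

## Compound list

1 | (2-bromo-4,5-dimethoxyphenyl)acetic acid | COc1cc(Br)c(CC(=O)O)cc1OC | starting material
2 | 2-(2-bromo-4,5-dimethoxyphenyl)-1-(1H-imidazol-1-yl)ethan-1-one | COc1cc(Br)c(CC(=O)n2ccnc2)cc1OC | intermediate (not isolated)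
3 | 2-(2-bromo-4,5-dimethoxyphenyl)-N-methoxy-N-methylacetamide | COc1cc(Br)c(CC(=O)N(C)OC)cc1OC | intermediate
4 | nona-1,8-diene | C=CCCCCCC=C | starting material
5 | 9-(non-8-en-1-yl)-9-borabicyclo[3.3.1]nonane | C=CCCCCCCCB1C2CCCC1CCC2 | intermediate (not isolated)
6 | 2-[4,5-dimethoxy-2-(non-8-en-1-yl)phenyl]-N-methoxy-N-methylacetamide | C=CCCCCCCCc1cc(OC)c(OC)cc1CC(=O)N(C)OC | intermediate
7 | bromomagnesium alkoxide of the tetrahedral vinyl adduct of 6 (chelated magnesium hemiaminal) | C=CC(O[Mg]Br)(Cc1cc(OC)c(OC)cc1CCCCCCCC=C)N(C)OC | intermediate (not isolated)
8 | 1-[4,5-dimethoxy-2-(non-8-en-1-yl)phenyl]but-3-en-2-one | C=CC(=O)Cc1cc(OC)c(OC)cc1CCCCCCCC=C | intermediate (precursor of the key step)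
9 | undec-10-enal | C=CCCCCCCCCC=O | starting material
10 | 1-[(1E)-undeca-1,10-dien-1-yl]pyrrolidine | C=CCCCCCCC/C=C/N1CCCC1 | intermediate (not isolated)
11 | rac-6-[4,5-dimethoxy-2-(non-8-en-1-yl)phenyl]-2-(non-8-en-1-yl)-5-oxohexanal | O=CC(CCCCCCCC=C)CCC(=O)Cc1cc(OC)c(OC)cc1CCCCCCCC=C | intermediate (not isolated)
12 | 2-[4,5-dimethoxy-2-(non-8-en-1-yl)phenyl]-3-hydroxy-4-(non-8-en-1-yl)cyclohexan-1-one (mixture of diastereomers) | O=C1CCC(CCCCCCCC=C)C(O)C1c1cc(OC)c(OC)cc1CCCCCCCC=C | intermediate (not isolated)
13 | rac-2-[4,5-dimethoxy-2-(non-8-en-1-yl)phenyl]-4-(non-8-en-1-yl)cyclohex-2-en-1-one | O=C1CCC(CCCCCCCC=C)C=C1c1cc(OC)c(OC)cc1CCCCCCCC=C | intermediate (product of the key step)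
14 | 2-[4,5-dimethoxy-2-(non-8-en-1-yl)phenyl]-6-hydroxy-4-(non-8-en-1-yl)cyclohex-2-en-1-one (racemic mixture of diastereomers) | O=C1C(O)CC(CCCCCCCC=C)C=C1c1cc(OC)c(OC)cc1CCCCCCCC=C | intermediate
15 | rac-3-[4,5-dimethoxy-2-(non-8-en-1-yl)phenyl]-5-(non-8-en-1-yl)cyclohex-3-ene-1,2-dione | O=C1C(=O)CC(CCCCCCCC=C)C=C1c1cc(OC)c(OC)cc1CCCCCCCC=C | intermediate (not isolated)
16 | 4',5'-dimethoxy-2',5-di(non-8-en-1-yl)-[1,1'-biphenyl]-2,3-diol | Oc1cc(CCCCCCCC=C)cc(-c2cc(OC)c(OC)cc2CCCCCCCC=C)c1O | intermediate
17 | 2,3,4',5'-tetramethoxy-2',5-di(non-8-en-1-yl)-1,1'-biphenyl | COc1cc(CCCCCCCC=C)cc(-c2cc(OC)c(OC)cc2CCCCCCCC=C)c1OC | intermediate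
18 | 9,9'-[(2,3,4',5'-tetramethoxy-[1,1'-biphenyl]-2',5-diyl)di(nonane-9,1-diyl)]bis(9-borabicyclo[3.3.1]nonane) | COc1cc(CCCCCCCCCB2C3CCCC2CCC3)cc(-c2cc(OC)c(OC)cc2CCCCCCCCCB2C3CCCC2CCC3)c1OC | intermediate (not isolated)
19 | 9,9'-(2,3,4',5'-tetramethoxy-[1,1'-biphenyl]-2',5-diyl)di(nonan-1-ol) | COc1cc(CCCCCCCCCO)cc(-c2cc(OC)c(OC)cc2CCCCCCCCCO)c1OC | intermediate
20 | 9,9'-(2,3,4',5'-tetramethoxy-[1,1'-biphenyl]-2',5-diyl)dinonanal | COc1cc(CCCCCCCCC=O)cc(-c2cc(OC)c(OC)cc2CCCCCCCCC=O)c1OC | intermediate
21 | 1,3-dimethoxybenzene | COc1cccc(OC)c1 | starting material
22 | 2,6-dimethoxyphenyllithium | [Li]c1c(OC)cccc1OC | intermediate (not isolated)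
23 | 9,9'-(2,3,4',5'-tetramethoxy-[1,1'-biphenyl]-2',5-diyl)bis[1-(2,6-dimethoxyphenyl)nonan-1-ol] (mixture of diastereomers) | COc1cc(CCCCCCCCC(O)c2c(OC)cccc2OC)cc(-c2cc(OC)c(OC)cc2CCCCCCCCC(O)c2c(OC)cccc2OC)c1OC | intermediate
24 | 9,9'-(2,3,4',5'-tetramethoxy-[1,1'-biphenyl]-2',5-diyl)bis[1-(2,6-dimethoxyphenyl)nonan-1-one] | COc1cc(CCCCCCCCC(=O)c2c(OC)cccc2OC)cc(-c2cc(OC)c(OC)cc2CCCCCCCCC(=O)c2c(OC)cccc2OC)c1OC | intermediate
25 | 9,9'-(2,3,4',5'-tetrahydroxy-[1,1'-biphenyl]-2',5-diyl)bis[1-(2,6-dihydroxyphenyl)nonan-1-one] (CNP0305015.0) | O=C(CCCCCCCCc1cc(O)c(O)c(-c2cc(O)c(O)cc2CCCCCCCCC(=O)c2c(O)cccc2O)c1)c1c(O)cccc1O | target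

## Step count and least certain steps

Total: 12 steps. Longest linear sequence: 12 steps (1 to 25); 4, 9 and 21 are purchased and enter at steps 2, 4 and 10.

Step 4 (key step). The acceptor is most likely to be lost by paths other than capture by 10: self-addition through its own benzylic position (8 is donor and acceptor in one molecule), amine-initiated oligomerisation, or a second addition of the first adduct to another molecule of 8. A lesser risk is that the aldol stops before dehydration. The fallback sets out from 6. After the CH2=CHMgBr addition, the chelate 7 is quenched with diethylamine and water in place of acid, which traps the enone as the storable Mannich base 4-(diethylamino)-1-[4,5-dimethoxy-2-(non-8-en-1-yl)phenyl]butan-2-one F1. Iodomethane in acetone converts it into the quaternary salt N,N-diethyl-4-[4,5-dimethoxy-2-(non-8-en-1-yl)phenyl]-N-methyl-3-oxobutan-1-aminium iodide F2. F2 is added in portions to preformed 10 in MeCN containing i-Pr2NEt, so that 8 is released by elimination only at low stationary concentration and is intercepted at once (the Mannich-base form of the Robinson annulation). The same buffered acetic acid treatment closes the ring, and the route is rejoined at 13.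

Step 3. The likely failures are deprotonation of the benzylic position of 6 by the basic Grignard reagent, conjugate addition of the released hydroxylamine during the quench, and polymerisation of 8 on concentration. The fallback sets out from 6. Reduction with i-Bu2AlH (THF, −78 °C) gives [4,5-dimethoxy-2-(non-8-en-1-yl)phenyl]acetaldehyde F3. Addition of CH2=CHMgBr premixed with CeCl3 at −78 °C, a much less basic reagent, gives the allylic alcohol rac-1-[4,5-dimethoxy-2-(non-8-en-1-yl)phenyl]but-3-en-2-ol F4, which can be stored. Oxidation with DMP immediately before step 4 rejoins the route at 8.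

Step 5. Regiocontrol may be lost if the cross-conjugated enolate equilibrates to the extended dienolate, which would be oxidised at C2 or C4; over-oxidation of the product enolate is the second risk. The fallback sets out from 13 and needs no preformed enolate: alpha-prime acetoxylation with Mn(OAc)3·2H2O (trivalent manganese) in benzene at reflux, a known alpha-prime-selective reaction of enones, gives 3-[4,5-dimethoxy-2-(non-8-en-1-yl)phenyl]-5-(non-8-en-1-yl)-2-oxocyclohex-3-en-1-yl acetate F5. K2CO3 in degassed MeOH cleaves the acetate and the route is rejoined at 14.

Step 6. Ring A may be over-oxidised to the ortho-quinone once it has aromatised, the new phenol may be methylthiomethylated by residual activated DMSO, or the catecholate may be oxidised by air in the amine-containing medium. The fallback sets out from 14 and over-oxidises on purpose. Excess DMP takes 14 through 15 and 16 to the ortho-quinone 3-[4,5-dimethoxy-2-(non-8-en-1-yl)phenyl]-5-(non-8-en-1-yl)cyclohexa-3,5-diene-1,2-dione F6. A reductive work-up with aqueous Na2S2O4 then returns all material to the catechol level, and the route is rejoined at 16.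

Step 12. Cleavage of the eight ethers may be incomplete, because partly cleaved aryloxyboron species can precipitate and stall, and the two catechols may be oxidised during aqueous work-up and chromatography. The fallback sets out from 24. The ethers are cleaved with AlI3 generated from AlCl3 and NaI in MeCN (iodide as the dealkylating nucleophile). The crude polyphenol is not purified but peracetylated (Ac2O, pyridine) to the air-stable octaacetate 2',5-bis[9-(2,6-diacetoxyphenyl)-9-oxononyl]-[1,1'-biphenyl]-2,3,4',5'-tetrayl tetraacetate F7, which can be chromatographed free of partly methylated material. Methanolysis with K2CO3 in degassed MeOH under argon, followed by acidification, rejoins the route at 25.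

## Further compounds

F1 | step 4 | 4-(diethylamino)-1-[4,5-dimethoxy-2-(non-8-en-1-yl)phenyl]butan-2-one | CCN(CC)CCC(=O)Cc1cc(OC)c(OC)cc1CCCCCCCC=C
F2 | step 4 | N,N-diethyl-4-[4,5-dimethoxy-2-(non-8-en-1-yl)phenyl]-N-methyl-3-oxobutan-1-aminium iodide | CC[N+](C)(CC)CCC(=O)Cc1cc(OC)c(OC)cc1CCCCCCCC=C.[I-]
F3 | step 3 | [4,5-dimethoxy-2-(non-8-en-1-yl)phenyl]acetaldehyde | O=CCc1cc(OC)c(OC)cc1CCCCCCCC=C
F4 | step 3 | rac-1-[4,5-dimethoxy-2-(non-8-en-1-yl)phenyl]but-3-en-2-ol | C=CC(O)Cc1cc(OC)c(OC)cc1CCCCCCCC=C
F5 | step 5 | 3-[4,5-dimethoxy-2-(non-8-en-1-yl)phenyl]-5-(non-8-en-1-yl)-2-oxocyclohex-3-en-1-yl acetate (racemic mixture of diastereomers) | CC(=O)OC1CC(CCCCCCCC=C)C=C(c2cc(OC)c(OC)cc2CCCCCCCC=C)C1=O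
F6 | step 6 | 3-[4,5-dimethoxy-2-(non-8-en-1-yl)phenyl]-5-(non-8-en-1-yl)cyclohexa-3,5-diene-1,2-dione | O=C1C(=O)C(c2cc(OC)c(OC)cc2CCCCCCCC=C)=CC(CCCCCCCC=C)=C1
F7 | step 12 | 2',5-bis[9-(2,6-diacetoxyphenyl)-9-oxononyl]-[1,1'-biphenyl]-2,3,4',5'-tetrayl tetraacetate | CC(=O)Oc1cccc(OC(C)=O)c1C(=O)CCCCCCCCc1cc(OC(C)=O)c(OC(C)=O)c(-c2cc(OC(C)=O)c(OC(C)=O)cc2CCCCCCCCC(=O)c2c(OC(C)=O)cccc2OC(C)=O)c1
A1 | alternative 1 | 2,3,4',5'-tetrakis(benzyloxy)-[1,1'-biphenyl]-2',5-dicarbaldehyde | O=Cc1cc(OCc2ccccc2)c(OCc2ccccc2)c(-c2cc(OCc3ccccc3)c(OCc3ccccc3)cc2C=O)c1
A2 | alternative 1 | {8-[2,6-bis(benzyloxy)phenyl]-8-oxooctyl}triphenylphosphonium bromide | O=C(CCCCCCC[P+](c1ccccc1)(c1ccccc1)c1ccccc1)c1c(OCc2ccccc2)cccc1OCc1ccccc1.[Br-]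
A3 | alternative 1 | (8Z,8'Z)-9,9'-[2,3,4',5'-tetrakis(benzyloxy)-[1,1'-biphenyl]-2',5-diyl]bis{1-[2,6-bis(benzyloxy)phenyl]non-8-en-1-one} | O=C(CCCCCC/C=C\c1cc(OCc2ccccc2)c(OCc2ccccc2)c(-c2cc(OCc3ccccc3)c(OCc3ccccc3)cc2/C=C\CCCCCCC(=O)c2c(OCc3ccccc3)cccc2OCc2ccccc2)c1)c1c(OCc2ccccc2)cccc1OCc1ccccc1
A4 | alternative 2 | 2,3,4',5'-tetramethoxy-2',5-bis[8-(2-{[tri(propan-2-yl)silyl]oxyethynyl}-1,3-dioxolan-2-yl)octyl]-1,1'-biphenyl | CC(C)[Si](OC#CC1(CCCCCCCCc2cc(OC)c(OC)c(-c3cc(OC)c(OC)cc3CCCCCCCCC3(C#CO[Si](C(C)C)(C(C)C)C(C)C)OCCO3)c2)OCCO1)(C(C)C)C(C)C
A5 | alternative 2 | cyclobut-2-en-1-one | O=C1CC=C1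
A6 | alternative 2 | bis(dioxolane) of the target skeleton with rings A and B as methyl ethers and rings C and D as mono[tri(propan-2-yl)silyl] ethers | CC(C)[Si](Oc1cccc(O)c1C1(CCCCCCCCc2cc(OC)c(OC)c(-c3cc(OC)c(OC)cc3CCCCCCCCC3(c4c(O)cccc4O[Si](C(C)C)(C(C)C)C(C)C)OCCO3)c2)OCCO1)(C(C)C)C(C)C
A7 | alternative 3 | 3,3'-[2,3,4',5'-tetrakis(2,2-dimethylpropanoyloxy)-[1,1'-biphenyl]-2',5-diyl]dipropanoic acid | CC(C)(C)C(=O)Oc1cc(CCC(=O)O)cc(-c2cc(OC(=O)C(C)(C)C)c(OC(=O)C(C)(C)C)cc2CCC(=O)O)c1OC(=O)C(C)(C)C
A8 | alternative 3 | 8-[2,6-bis(2,2-dimethylpropanoyloxy)phenyl]-8-oxooctanoic acid | CC(C)(C)C(=O)Oc1cccc(OC(=O)C(C)(C)C)c1C(=O)CCCCCCC(=O)O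
A9 | alternative 3 | octakis(2,2-dimethylpropanoate) of 25 | CC(C)(C)C(=O)Oc1cccc(OC(=O)C(C)(C)C)c1C(=O)CCCCCCCCc1cc(OC(=O)C(C)(C)C)c(OC(=O)C(C)(C)C)c(-c2cc(OC(=O)C(C)(C)C)c(OC(=O)C(C)(C)C)cc2CCCCCCCCC(=O)c2c(OC(=O)C(C)(C)C)cccc2OC(=O)C(C)(C)C)c1
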